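**Retrosynthetic overview**

1. Lignan numbering is used: the oxolane ring is O1–C7–C8–C8'–C9'; C7 bears the guaiacyl ring, C8 the C9 hydroxymethyl arm, and C8' the benzylic carbinol C7' with the catechol ring. The target is the all-trans oxolane (7S,8R,8'S,7'R).
2. Enabling feature: C8 carries only a one-carbon arm and C8' carries a benzylic carbinol. With C9 carried as a vinyl group, O1–C7–C8 is a latent 2-aryl-3-vinyloxirane (alkoxide at O1, π-allyl terminus at C8). With C7' carried as a ketone, C9'=C8' is the β,α pair of an aryl vinyl ketone.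
3. Key disconnection: O1–C9' and C8–C8' are formed together in a palladium-catalysed formal [3+2] cycloaddition (oxa-Michael addition, then allylic alkylation) of vinyloxirane 4 with enone 7. This closes the oxolane and sets C8 and C8' from C7.
4. After the key step: C7' by CBS reduction, vinyl to CH2OH by oxidative cleavage and reduction, then removal of three pivalates. Before it: 4 from coniferaldehyde (acylation, Wittig, Shi epoxidation) and 7 from 3',4'-dihydroxyacetophenone (acylation, α-methylenation).
5. Ring order: the temporary oxirane (step 3) is consumed when the oxolane, the only ring built, is closed (step 6).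

Key step: step 6

Remark: species that exist only bound to a catalyst (the π-allylpalladium zwitterion, the dioxirane, the osmate ester) are described in the Why lines and are not numbered.

**Route**

Step 1
Reactants: 1 coniferaldehyde
Product: 2 O-pivaloylconiferaldehyde
Conditions: PivCl (1.2 equiv), Et3N (1.5 equiv), DMAP (5 mol %), CH2Cl2, 0 °C → rt
Reagents that add atoms: pivaloyl chloride, CC(C)(C)C(=O)Cl
Why: DMAP-catalysed acylation of the phenol gives a hindered aryl pivalate that should survive the ylide, the pH 10.5 buffer and NaBH4, and that makes the arene a weak para donor so the benzylic oxirane of step 3 is not ionised.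

Step 2
Reactants: 2 O-pivaloylconiferaldehyde
Product: 3 (E)-1-aryl-1,3-butadiene
Conditions: Ph3PCH3Br (1.1 equiv), KOt-Bu (1.05 equiv), THF, 0 °C; then 2, −78 → 0 °C
Reagents that add atoms: methyltriphenylphosphonium bromide, C[P+](c1ccccc1)(c1ccccc1)c1ccccc1.[Br-]
Why: Wittig methylenation of the enal by 1,2-addition should leave the existing (E) double bond untouched and react far faster with the aldehyde than with the hindered aryl ester.

Step 3
Reactants: 3 (E)-1-aryl-1,3-butadiene
Product: 4 (2R,3R)-2-aryl-3-vinyloxirane
Conditions: D-fructose-derived Shi ketone (0.3 equiv), KHSO5 (as 2KHSO5·KHSO4·K2SO4, 1.4 equiv), K2CO3, Bu4NHSO4 (cat.), MeCN–CH2(OMe)2 / aq. Na2B4O7–Na2EDTA buffer (pH 10.5), −10 → 0 °C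
Reagents that add atoms: potassium peroxymonosulfate KHSO5, [K+].[O-]S(=O)(=O)OO
Why: In the Shi asymmetric epoxidation the chiral dioxirane should attack the trans-disubstituted, aryl-conjugated double bond in preference to the terminal one and, by analogy with trans-β-methylstyrene, give the (2R,3R)-oxirane, which fixes the benzylic centre that becomes C7.

Step 4
Reactants: 5 3',4'-dihydroxyacetophenone
Product: 6 3',4'-bis(pivaloyloxy)acetophenone
Conditions: PivCl (2.4 equiv), Et3N (3 equiv), DMAP (5 mol %), CH2Cl2, 0 °C → rt
Reagents that add atoms: pivaloyl chloride, CC(C)(C)C(=O)Cl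
Why: Acylation of both phenols protects the catechol against oxidation and base, and the ester groups make the later enone more electrophilic.

Step 5
Reactants: 6 3',4'-bis(pivaloyloxy)acetophenone
Product: 7 aryl vinyl ketone
Conditions: (CH2O)n (3 equiv), i-Pr2NH·CF3CO2H (1 equiv), CF3CO2H (10 mol %), THF, reflux; used freshly prepared
Reagents that add atoms: paraformaldehyde (as formaldehyde), C=O
Why: Mannich condensation with formaldehyde and elimination of the amine (direct α-methylenation of an aryl methyl ketone) should give the vinyl ketone under mildly acidic conditions that leave the pivalates intact.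

Step 6
Reactants: 4 (2R,3R)-2-aryl-3-vinyloxirane; 7 aryl vinyl ketone
Product: 8 all-trans 2-aryl-3-vinyl-4-aroyloxolane (7S,8S,8'S)
Conditions: Pd2(dba)3·CHCl3 (2.5 mol %), dppe (6 mol %), THF, 0 °C → rt, 7 (1.3 equiv) added over 2 h
Reagents that add atoms: none
Why: Zerovalent palladium ionises the allylic C–O bond of 4 with inversion, leaving the benzylic C–O centre untouched, to give a zwitterionic π-allylpalladium alkoxide; the alkoxide adds to the unsubstituted β-carbon of 7 (oxa-Michael, new O1–C9' bond) and the resulting aryl ketone enolate attacks the substituted allyl terminus anti to palladium (new C8–C8' bond), releasing the catalyst. The closest known reaction type is the palladium-catalysed formal [3+2] cycloaddition of vinyloxiranes with Michael acceptors, α,β-unsaturated ketones included (oxa-Michael addition followed by Tsuji–Trost allylic alkylation). The oxolane ring is closed in the C–C bond-forming event, a 5-exo attack of the enolate carbon on the allyl terminus, the other two allyl carbons remaining as the exocyclic vinyl group. C8 is controlled by C7: ionisation and alkylation both go with inversion, so the trans-oxirane maps onto the 7,8-trans oxolane, which is also the isomer favoured sterically if the allyl faces exchange; C8', the α-carbon of the ketone, is set in the same closure with the aroyl group trans to the vinyl group and, being enolisable, can be equilibrated to this all-trans arrangement. The step needs 1,4- rather than 1,2-addition of the alkoxide, attack at the internal rather than the terminal allyl carbon (five- versus seven-membered ring), and trapping faster than hydride shift of the zwitterion or enolate-initiated oligomerisation of 7; the unhindered, strongly electrophilic vinyl ketone, the kinetic preference for the five-membered ring and the slow addition of 7 should secure these.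

Step 7
Reactants: 8 all-trans 2-aryl-3-vinyl-4-aroyloxolane
Product: 9 (7'R)-benzylic alcohol
Conditions: 2-methyl-CBS-oxazaborolidine (0.3 equiv) of the sense that gives the (7'R)-alcohol, catecholborane (2 equiv), toluene, −78 → −40 °C; then MeOH, aq. NaHCO3
Reagents that add atoms: none
Why: In the Corey–Bakshi–Shibata reduction the chosen oxazaborolidine enantiomer should bind the ketone with the aryl group as the large substituent and deliver hydride to give the (R)-carbinol at C7' under catalyst control, while catecholborane at low temperature leaves the vinyl group and the pivalates untouched.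

Step 8
Reactants: 9 (7'R)-benzylic alcohol
Product: 12 primary alcohol (the target as its tripivalate), via diol 10 (not isolated), via aldehyde 11 (not isolated)
Conditions: OsO4 (2 mol %), NaIO4 (4 equiv), 2,6-lutidine (2 equiv), dioxane–H2O (3:1), rt; then NaBH4 (excess), MeOH, 0 °C
Reagents that add atoms: OsO4, O=[Os](=O)(=O)=O; NaIO4, [Na+].[O-]I(=O)(=O)=O
Why: Lemieux–Johnson cleavage of the only alkene followed by NaBH4 reduction in the same flask should convert the vinyl group into the C9 hydroxymethyl group without touching a stereocentre, the β-alkoxy aldehyde being reduced before it can epimerise or eliminate.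

Step 9
Reactants: 12 primary alcohol (tripivalate)
Product: 13 target, CNP0197133.1
Conditions: K2CO3 (1.5 equiv), degassed MeOH, under argon, 0 °C → rt; then aq. NH4Cl
Reagents that add atoms: none
Why: Base-mediated transesterification of the three aryl pivalates with methanol should release the phenols without affecting the benzylic ether, the benzylic alcohol or any stereocentre, and exclusion of oxygen protects the catechol.

**Compound list**

1 | coniferaldehyde, (2E)-3-(4-hydroxy-3-methoxyphenyl)prop-2-enal | COc1cc(/C=C/C=O)ccc1O | starting material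
2 | 2-methoxy-4-[(1E)-3-oxoprop-1-en-1-yl]phenyl 2,2-dimethylpropanoate | COc1cc(/C=C/C=O)ccc1OC(=O)C(C)(C)C | intermediate
3 | 4-[(1E)-buta-1,3-dien-1-yl]-2-methoxyphenyl 2,2-dimethylpropanoate | COc1cc(/C=C/C=C)ccc1OC(=O)C(C)(C)C | intermediate
4 | 4-[(2R,3R)-3-ethenyloxiran-2-yl]-2-methoxyphenyl 2,2-dimethylpropanoate (trans-oxirane) | C=C[C@H]1O[C@@H]1c1ccc(OC(=O)C(C)(C)C)c(OC)c1 | intermediate
5 | 1-(3,4-dihydroxyphenyl)ethan-1-one | CC(=O)c1ccc(O)c(O)c1 | starting material
6 | 4-acetyl-1,2-phenylene bis(2,2-dimethylpropanoate) | CC(=O)c1ccc(OC(=O)C(C)(C)C)c(OC(=O)C(C)(C)C)c1 | intermediate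
7 | 4-(prop-2-enoyl)-1,2-phenylene bis(2,2-dimethylpropanoate) | C=CC(=O)c1ccc(OC(=O)C(C)(C)C)c(OC(=O)C(C)(C)C)c1 | intermediate
8 | 4-{[(3S,4S,5S)-4-ethenyl-5-(3-methoxy-4-pivaloyloxyphenyl)oxolan-3-yl]carbonyl}-1,2-phenylene bis(2,2-dimethylpropanoate), all-trans | COc1cc([C@H]2OC[C@@H](C(=O)c3ccc(OC(=O)C(C)(C)C)c(OC(=O)C(C)(C)C)c3)[C@@H]2C=C)ccc1OC(=O)C(C)(C)C | intermediate
9 | 4-{(R)-[(3S,4S,5S)-4-ethenyl-5-(3-methoxy-4-pivaloyloxyphenyl)oxolan-3-yl](hydroxy)methyl}-1,2-phenylene bis(2,2-dimethylpropanoate) | COc1cc([C@H]2OC[C@@H]([C@@H](O)c3ccc(OC(=O)C(C)(C)C)c(OC(=O)C(C)(C)C)c3)[C@@H]2C=C)ccc1OC(=O)C(C)(C)C | intermediate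
10 | 1,2-diol from dihydroxylation of the vinyl group of 9 (both epimers at the new carbinol carbon, other centres as in 9) | COc1cc([C@H]2OC[C@@H]([C@@H](O)c3ccc(OC(=O)C(C)(C)C)c(OC(=O)C(C)(C)C)c3)[C@@H]2C(O)CO)ccc1OC(=O)C(C)(C)C | intermediate
11 | oxolane-3-carbaldehyde from glycol cleavage of 10 (ring and carbinol centres as in 9) | COc1cc([C@H]2OC[C@@H]([C@@H](O)c3ccc(OC(=O)C(C)(C)C)c(OC(=O)C(C)(C)C)c3)[C@@H]2C=O)ccc1OC(=O)C(C)(C)C | intermediate
12 | 4-{(R)-hydroxy[(3S,4R,5S)-4-(hydroxymethyl)-5-(3-methoxy-4-pivaloyloxyphenyl)oxolan-3-yl]methyl}-1,2-phenylene bis(2,2-dimethylpropanoate) | COc1cc([C@H]2OC[C@@H]([C@@H](O)c3ccc(OC(=O)C(C)(C)C)c(OC(=O)C(C)(C)C)c3)[C@@H]2CO)ccc1OC(=O)C(C)(C)C | intermediate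
13 | 4-{(R)-hydroxy[(3S,4R,5S)-5-(4-hydroxy-3-methoxyphenyl)-4-(hydroxymethyl)oxolan-3-yl]methyl}benzene-1,2-diol | COc1cc([C@H]2OC[C@@H]([C@@H](O)c3ccc(O)c(O)c3)[C@@H]2CO)ccc1O | target

**Summary**

Total step count: 9. Longest linear sequence: 7 steps (1, 2, 3, 6, 7, 8, 9); steps 4 and 5 form the convergent enone branch.

**Steps most likely to fail**

Step 6 (key step). The zwitterion may be diverted before it is trapped (hydride shift to an aryl ketone, closure to a dihydrofuran), the enolate may add to a second molecule of 7 instead of closing the ring, and exchange of the allyl faces may erode the 7,8-trans selectivity. The fallback sets out from 4 and comes back at 8, making the two bonds separately. Oxirane 4 is opened by 1,4-addition of acetic acid (Pd(PPh3)4 cat., AcOH, THF, 0 °C), the acid quenching the alkoxide at once, to give the (E)-hydroxy allylic acetate F1. The secondary alcohol of F1 is added to enone 7 under phosphine catalysis (PMe3 10 mol %, THF, rt; oxa-Michael addition with no palladium present) to give the keto ether F2. F2 is then closed by intramolecular Tsuji–Trost alkylation of its preformed lithium enolate (LiHMDS, THF, −78 °C; then Pd(PPh3)4, → rt), a 5-exo closure in which the pseudo-equatorial aryl group should favour the trans isomer, giving 8.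

Step 7. Facial selectivity may be poor if the bias of the α-stereocentre C8' opposes the catalyst (mismatched pair), and the hindered α-branched aryl ketone may react slowly.

Step 3. Epoxidation may occur at the terminal double bond or at both, enantioface control may be incomplete, and the benzylic allylic oxirane may open hydrolytically in the aqueous buffer or during purification. The fallback sets out from 2 and comes back at 4, building the oxirane before the vinyl group exists. Luche reduction of 2 (NaBH4, CeCl3·7H2O, MeOH, 0 °C) gives the cinnamyl alcohol F3. Sharpless asymmetric epoxidation of F3 (Ti(Oi-Pr)4, D-(−)-diethyl tartrate, t-BuOOH, 4 Å molecular sieves, CH2Cl2, −20 °C) gives the (2R,3R)-epoxy alcohol F4. Parikh–Doering oxidation of F4 (SO3·pyridine, DMSO, i-Pr2NEt, CH2Cl2, 0 °C) gives the epoxy aldehyde F5. Wittig methylenation of F5 (Ph3PCH3Br, KOt-Bu, THF, −78 → 0 °C) gives 4.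

**Further compounds**

F1 | step 6 | 4-[(1S,2E)-4-acetoxy-1-hydroxybut-2-en-1-yl]-2-methoxyphenyl 2,2-dimethylpropanoate | COc1cc([C@@H](O)/C=C/COC(C)=O)ccc1OC(=O)C(C)(C)C
F2 | step 6 | 4-{3-[(1S,2E)-4-acetoxy-1-(3-methoxy-4-pivaloyloxyphenyl)but-2-en-1-yloxy]propanoyl}-1,2-phenylene bis(2,2-dimethylpropanoate) | COc1cc([C@@H](OCCC(=O)c2ccc(OC(=O)C(C)(C)C)c(OC(=O)C(C)(C)C)c2)/C=C/COC(C)=O)ccc1OC(=O)C(C)(C)C
F3 | step 3 | 4-[(1E)-3-hydroxyprop-1-en-1-yl]-2-methoxyphenyl 2,2-dimethylpropanoate | COc1cc(/C=C/CO)ccc1OC(=O)C(C)(C)C
F4 | step 3 | 4-[(2R,3R)-3-(hydroxymethyl)oxiran-2-yl]-2-methoxyphenyl 2,2-dimethylpropanoate | OC[C@H]1O[C@@H]1c1ccc(OC(=O)C(C)(C)C)c(OC)c1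
F5 | step 3 | 4-[(2R,3S)-3-formyloxiran-2-yl]-2-methoxyphenyl 2,2-dimethylpropanoate | O=C[C@H]1O[C@@H]1c1ccc(OC(=O)C(C)(C)C)c(OC)c1
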